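The leftover is what puzzles me in this flask: I expect first end groups to remain at the time asked, though they are charged 1.00 equiv to one with second end groups and have a half-life by the first step of 2.7 h, shorter than the 40 h allowed.

first end groups 0.20 M; second end groups 1.00 equiv; third end groups 0.250 equiv; time 40 h

- how much of the first end groups has reacted by 40 h
- how much links there is at 40 h, in percent of the first end groups charged

    first end groups + second end groups → links (k1 = 1.3 M⁻¹ h⁻¹)
    second end groups + third end groups → links of the second sort (k2 = 1.9 M⁻¹ h⁻¹)
    second end groups → decomposed reagent (k3 = 0.19 h⁻¹)
    links ⇌ isomer of the product (K4 = 0.39, k4 = 0.21 h⁻¹)

That half-life holds the second end groups at their charge, but they are pulled down three ways, and I rate each at the start as a pseudo-first-order loss, partners as charged: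

to links: 0.260 h⁻¹
to links of the second sort: 0.0950 h⁻¹
to decomposed reagent: 0.19 h⁻¹

The other two ways together outrun the way to links, and the three give second end groups a half-life of 1.27 h, much shorter than 40 h, so I reckon on how they divide rather than on time. The zero of my scale is the statistical case, where each second end group takes a path in proportion to these rates and the proportions hold. The share going to links is then φ = 47.7%, and:

reacted = φ × equivalents of second end groups = 47.7%

Links and isomer relax with a half-life of 0.926 h, shorter than 40 h, so, taking the equilibrium constant as isomer over links:

links = reacted ÷ (1 + 0.39) = 34.3%

The forecast gives 43.8% reacted and 31.5% links, saying “the first end groups stall at about 44% conversion”. The flask gives 43.7% and 31.5%, with 0% of the second end groups, the limiting reagent, left against 56% of the first.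

My conversion stands 4 percentage points above the result, and the proportions do not hold: use of second end groups by the way to links over use by decomposition falls from 1.4 at the start to 1.1 at 1.30 h. In the neighbour flask with 1.00 equiv of third end groups, the second way rises to 0.380 h⁻¹, so φ becomes 31.3%, which gives 22.5% links. That neighbour flask shows 31.0% reacted and 22.3% links.

(All constants are invented; the flask was simulated.)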